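A unit first: molar per hour, the pace at which a flask eats starting material, set against the 37 mM of gas a saturated solution holds.

all flasks: gas 37 mM (held)
- birch: starting material 0.21 M; temperature 45 °C; run made earlier
- larch: starting material 0.32 M; temperature 80 °C; run made earlier
- Wednesday's: starting material 0.42 M; temperature 80 °C; time 25 h
- Monday's: starting material 0.42 M; temperature 50 °C; time 25 h
- Sunday's: starting material 0.42 M; at 50 °C until 20 h, from then on at 110 °C; time 25 h
- Tuesday's: starting material 0.42 M; temperature 110 °C; time 25 h

| run | time / h | target / % | starting material / % |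
|---|---|---|---|
| birch | 25.0 | 5.0 | 92.4 |
| birch | 60.0 | 15.8 | 67.8 |
| birch | 120 | 35.2 | 18.1 |
| birch | 192 | 41.1 | 1.6 |
| larch | 4.00 | 12.9 | 64.9 |
| larch | 10.0 | 30.6 | 5.7 |
| larch | 20.0 | 33.2 | 0 |
| larch | 30.0 | 33.2 | 0.2 |

(readings scatter by 0.3 percentage points)

1. the flask that comes out highest in amount of target, in percent of the starting material charged, or "all alike" when all lie within 1.5 percentage points (Wednesday's / Monday's / Sunday's / Tuesday's / all alike)
2. target at the end, in percent of the starting material charged, Wednesday's
3. target at the end, in percent of the starting material charged, Monday's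
4. target at the end, in percent of the starting material charged, Sunday's
5. target at the end, in percent of the starting material charged, Tuesday's

- at the start none of the gas is in solution

I solve two ends. With gas free, a flask is chemistry alone. Of my two runs I take birch as the nearer to that end, as its pace below is slower than larch's, and it reads 41.1% target with 1.6% starting material left, higher than larch's 33.2%. With gas starved, where transfer is the rate-limiting step, and if one gas goes into each target, a single solution's worth gives c(gas)/c(starting material) = 8.81% target. Larch's target already equals 2.87 such fills, so gas comes in during a run. Where a flask lies between the ends I read from its stock life, the time one saturated fill of gas lasts at the flask's pace of starting material loss: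

stock life = c(gas) / pace

larch, 4.00 h to 10.0 h: pace 0.0316 M h⁻¹, stock life 1.17 h

birch, 60.0 h to 120 h: pace 0.00174 M h⁻¹, stock life 21.3 h

From birch to larch, heat and charge together multiplied the pace by 18.2. I take Tuesday's as a like step again: pace 0.573 M h⁻¹, stock life 0.0646 h, which is shorter than larch's. So I put Tuesday's below the midpoint of the ends, 25.0%. Sunday's should join it, since birch lost 7.60% in 25.0 h and the larger part of Sunday's charge should meet the heat.

The forecast differs. It says “Wednesday's and Tuesday's flasks should finish”, and gives Wednesday's 30.5%, Monday's 10%, Sunday's 29.5% and Tuesday's 27%, with Wednesday's highest.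

The flasks give Wednesday's 28.8%, Monday's 12.4%, Sunday's 14.2% and Tuesday's 14.1%, so Wednesday's is highest.

    starting material + partner + by-product → target + 2 by-product (k = 0.00180 L² mol⁻² s⁻¹, Ea = 73.0 kJ mol⁻¹)
    starting material + partner → target + by-product (k = 2.20 × 10⁻⁵ L mol⁻¹ s⁻¹, Ea = 88.0 kJ mol⁻¹)
    starting material + target → side product (k = 5.20 × 10⁻⁵ L mol⁻¹ s⁻¹, Ea = 72.0 kJ mol⁻¹)
    2 starting material → homo dimer (k = 3.30 × 10⁻⁸ L mol⁻¹ s⁻¹, Ea = 86.0 kJ mol⁻¹)
    gas ⇌ partner, rate k5*(csat - [partner]) (kL = 4.60 × 10⁻⁴ s⁻¹)
    (constants at 50 °C)

Tuesday's ends with 83.7% side product. It reached 30.0% conversion in 1.35 h, an average pace of 0.0934 M h⁻¹, below my guess. Its stock life is 0.396 h, shorter than the transfer time 1/k5 of 0.604 h, while larch's 1.17 h is longer.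

Take Monday's flask with 1.7 M of starting material. Monday's own stock life is 7.64 h; if pace grows at least in proportion to charge, the neighbour's is at most 1.89 h. Computed, its 28% left gives 0.761 h, with partner down to 0.0153 M against Monday's 0.0332 M and target at 14.4%.

(Readings and results are simulated for substances that don't exist; noise was put on by code.)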